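The runs are calculated for substances that don't exist; noise was put on by code.

Divide the fall of links plus first end groups per minute by the free first end groups beside it. From 40.0 min to 120 min in the violet run this gives 0.0366 /min. Call it the drain constant, a pseudo-first-order constant, and read it as a reading with a scatter of 0.3 percentage points on each value.

| setting | violet | flask |
|---|---|---|
| first end groups | 20 mM | 20 mM |
| second end groups | 1.05 equiv | 1.05 equiv |
| remark | the very flask that is asked about, followed so far |  |
| time |  | 3.0 h |

- violet (time / min: links / %, first end groups / %): 15.0: 90.9, 2.5; 40.0: 89.9, 1.7; 80.0: 88.1, 1.4; 120: 86.0, 1.5

(scatter of a reading: 0.3 percentage points)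

- eta: at 3.0 h add first end groups, 50.0% of the amount charged, then wait 1.5 h
- gamma: at 3.0 h take out 90% of the by-product then present, then wait 1.5 h
- zeta: at 3.0 h add second end groups, 100% of the amount charged, then wait 1.5 h
- alpha: change nothing and wait 1.5 h more

- additions leave the volume as it is
- a reading or a percentage of links counts all its forms, free or not

- links, in percent of the first end groups first charged, at 3.0 h
- which option adds most links ("none" when 2 percentage points or less is all one gets) (eta / gamma / zeta / alpha / none)
- links present, in percent of the first end groups first charged, after eta
- links present, in percent of the first end groups first charged, after gamma

Now decide the next step. My reckoning takes 1.5% free from the last reading and carries links to 82.7% at 3.0 h. Waiting costs 4.9 points more. Gamma and zeta can capture little beyond the free first end groups, and those are fewer than the margin of 2 points.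

Eta raises the drain at once, since 50.0% goes in beside 1.5%. By the forecast's count, about 21% of second end groups are unused, and whatever lacks a partner stays free. Assume each loss takes one first end group and one link out of the sum, so that the sum counts each loss twice: free first end groups then halve by this drain in 37.9 min, short against the wait of 90 min, and in the violet run links paid: they fell from 89.9% to 86.0% while first end groups stayed near 1.4%. So book that excess against links, expect eta to lose, and charge nothing: my answer is none.

The forecast differs. It reads 0.034/min, gives 83.4% (82.3% to 84.4%), 84.3% after gamma and 96% after eta, and chooses eta: “as the excess first end groups die, links drain back to about 96”.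

The flask gives 83.1%, 83.5% after gamma, 68.0% after eta, and best: none.

    first end groups + second end groups ⇌ links + by-product (K = 190, k = 1.20 /M/s)
    first end groups + by-product → side product A (k = 0.00340 /M/s)
    crystals ⇌ links, rate k3*(cs3 - [links]) while solid is left; crystals form when [links] > cs3 (solubility = 7.60 mM, k = 0.0380 /s)
    first end groups + links → side product B (k = 0.0400 /M/s)

In this flask coupling ran first, half its turnover done by 0.538 min, and crystals grew next, half by 1.52 min. Then, while crystals shrank from 52.8% at 0.300 h to 45.1% at 3.00 h, dissolved links stood at 38.0% and first end groups carried links into side product B, which counts as two. The drain constant with 1.11% free gives a fall of 3.7 points over the wait, and alpha lost 3.6 points. In the neighbour at 50 mM, free first end groups stood at 0.529 of this flask's value, and side product B at 0.625.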